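The C4–C4a bond of the pyran (ring B) is cut and the carbocycle (ring A) is treated as a hydroxyquinone. The feature used is the peri pair C4–OMe/C5–OH around C4a: C5–OH is a former quinone carbonyl that makes C4a an acceptor, and C3=C4(OMe) is an enol ether that is a donor at C4. In one operation a tert-butoxyquinone carrying an α-alkoxy dimethyl acetal on its C1 methylene is unmasked, converted into that enol ether and cyclised onto C4a; aromatisation and aerial oxidation give the pyranoquinone. The quinone comes from a squarate by ring expansion; C7 is set last by enantioselective acyloxylation.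

Key step: step 6

Numbering: atom numbers are those of the isochromene skeleton of the target (C1, O2, C3, C4, C4a, C5, C6, C7, C8, C8a).
Assumption: for step 7 the (R,R)-lactamide iodane is written; the sense of induction on this enolate is not known beforehand, and the equally accessible (S,S)-reagent would replace it unchanged if that is the one that gives the (7R)-ester.

Step 1
Reactants: 1 (3-bromopropoxy)(tert-butyl)dimethylsilane; 2 2,2-dimethoxyacetaldehyde (water-free)
Product: 4 rac-5-[(tert-butyldimethylsilyl)oxy]-1,1-dimethoxypentan-2-ol, via Grignard reagent 3 (not isolated)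
Conditions: Mg, I2 (cat.), THF, 45 °C; then 2, −78 → 0 °C; aq. NH4Cl
Reagents that add atoms: none
Why: Grignard addition to the only carbonyl group of 2 should give the α-hydroxy acetal; the new carbinol centre is left racemic on purpose, because this carbon becomes the sp2 atom C3 in step 6.

Step 2
Reactants: 4 rac-5-[(tert-butyldimethylsilyl)oxy]-1,1-dimethoxypentan-2-ol; 5 3-bromoprop-1-yne
Product: 6 rac-tert-butyl{[5,5-dimethoxy-4-(prop-2-yn-1-yloxy)pentyl]oxy}dimethylsilane
Conditions: NaH, THF/DMF, 0 °C; then 5, Bu4NI (cat.), 0 → 25 °C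
Reagents that add atoms: none
Why: Williamson ether synthesis with an unhindered propargylic bromide should install O2, the future C1 (CH2) and the two alkyne carbons that become C8a and C4a, while acetal and silyl ether are inert to NaH.

Step 3
Reactants: 7 3,4-di-tert-butoxycyclobut-3-ene-1,2-dione
Product: 9 3-tert-butoxy-4-methylcyclobut-3-ene-1,2-dione, via lithium alkoxide 8 (not isolated)
Conditions: methyllithium, THF, −78 °C; then (CF3CO)2O, −78 → 0 °C
Reagents that add atoms: methyllithium, C[Li]
Why: Standard squarate-to-cyclobutenedione sequence: 1,2-addition of methyllithium gives alkoxide 8, and O-trifluoroacetylation, ionisation to the alkoxy-stabilised cyclobutenyl cation and loss of the tert-butyl group as its trifluoroacetate should give the dione that carries the future C7 methyl group.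

Step 4
Reactants: 6 rac-tert-butyl{[5,5-dimethoxy-4-(prop-2-yn-1-yloxy)pentyl]oxy}dimethylsilane; 9 3-tert-butoxy-4-methylcyclobut-3-ene-1,2-dione
Product: 11 3-tert-butoxy-4-[3-({5-[(tert-butyldimethylsilyl)oxy]-1,1-dimethoxypentan-2-yl}oxy)prop-1-yn-1-yl]-4-hydroxy-2-methylcyclobut-2-en-1-one (diastereomer mixture), via lithium acetylide 10 (not isolated)
Conditions: n-butyllithium, THF, −78 °C; then 9, −78 °C; aq. NH4Cl
Reagents that add atoms: none
Why: 1,2-Addition of a lithium acetylide to a cyclobutenedione should occur at the carbonyl next to the tert-butoxy-bearing carbon, because the other carbonyl is a deactivated vinylogous ester; this places the future C5 oxygen next to the future C6 oxygen, and both new stereocentres are destroyed in steps 5 and 6.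

Step 5
Reactants: 11 3-tert-butoxy-4-[3-({5-[(tert-butyldimethylsilyl)oxy]-1,1-dimethoxypentan-2-yl}oxy)prop-1-yn-1-yl]-4-hydroxy-2-methylcyclobut-2-en-1-one
Product: 13 rac-2-tert-butoxy-5-[({5-[(tert-butyldimethylsilyl)oxy]-1,1-dimethoxypentan-2-yl}oxy)methyl]-3-methylcyclohexa-2,5-diene-1,4-dione, via enynylketene 12 (not isolated)
Conditions: toluene (degassed), 110 °C
Reagents that add atoms: none
Why: Moore rearrangement: 4π-electrocyclic ring opening with outward rotation of the hydroxyl gives (Z)-enynylketene 12, the ketene carbon bonds to the distal alkyne carbon, and hydrogen transfer from O–H should give the quinone with the ketene carbon as C8, the carbinol carbon as C5 and the alkyne carbons as C4a (H) and C8a (CH2O).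

Step 6
Reactants: 13 rac-2-tert-butoxy-5-[({5-[(tert-butyldimethylsilyl)oxy]-1,1-dimethoxypentan-2-yl}oxy)methyl]-3-methylcyclohexa-2,5-diene-1,4-dione
Product: 17 3-{3-[(tert-butyldimethylsilyl)oxy]propyl}-6-hydroxy-4-methoxy-7-methyl-1H-isochromene-5,8-dione, via enol ether 14 (not isolated), via tris(trimethylsilyl) ether 15 (not isolated), via triol 16 (not isolated)
Conditions: TMSOTf (4.5 equiv), 2,6-di-tert-butyl-4-methylpyridine (5 equiv), CH2Cl2, −78 → −20 °C; then MeOH/H2O, air, 25 °C
Reagents that add atoms: none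
Why: TMSOTf should first cleave the tert-butyl vinylogous ester (loss of 2-methylpropene) and ionise the dimethyl acetal, and the hindered base removes the C3 proton to give enol ether 14 as an E/Z mixture, both isomers converging on the same product. Silylation of the more basic vinylogous-ester carbonyl C8=O then makes C4a the acceptor and the enol ether carbon C4 adds to it in an intramolecular Mukaiyama–Michael reaction, the closest known type being the Lewis-acid-promoted conjugate addition of enol ethers and silyl enol ethers to quinones. Ring B closes in a 6-endo-trig mode with respect to the C4a=C8a bond (the topology of an oxa-Pictet–Spengler closure with reversed polarity); loss of the C4 proton from the C3 oxocarbenium ion restores the methyl enol ether, and enolisation of C4a–H aromatises ring A, which drives the step and turns the C5 carbonyl into the C5 hydroxyl. No stereocentre survives the step. The selectivity needed is C4-to-C4a bonding: attack by C3 would be a 5-endo closure, and attack at the fully substituted carbon C8a would give a spiro adduct that cannot aromatise and should revert under the Lewis acid. Silylation of the three phenols in 15 prevents redox exchange with unreacted quinone, and hydrolysis in air should give triol 16, which autoxidises to hydroxyquinone 17.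

Step 7
Reactants: 17 3-{3-[(tert-butyldimethylsilyl)oxy]propyl}-6-hydroxy-4-methoxy-7-methyl-1H-isochromene-5,8-dione
Product: 19 (7R)-3-{3-[(tert-butyldimethylsilyl)oxy]propyl}-5-hydroxy-4-methoxy-7-methyl-6,8-dioxo-7,8-dihydro-6H-isochromen-7-yl butanoate, via trione 18 (not isolated)
Conditions: chiral aryl-λ3-iodane bis(butanoate) (1.2 equiv; made beforehand from the (R,R)-iodoarene, NaBO3·4H2O and butanoic acid), CH2Cl2, −40 °C; then Et3N (0.1 equiv), −40 → 0 °C
Reagents that add atoms: (R,R)-2,2'-{[2-(dibutanoyloxy-λ3-iodanyl)-1,3-phenylene]bis(oxy)}bis[N-(2,4,6-trimethylphenyl)propanamide], C[C@@H](Oc1cccc(O[C@H](C)C(=O)Nc2c(C)cc(C)cc2C)c1I(OC(=O)CCC)OC(=O)CCC)C(=O)Nc1c(C)cc(C)cc1C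
Why: Proposed new method: exchange of one butanoate on iodine for the acidic enol oxygen O6 of 17 should give an O-bound aryl-λ3-iodanyl enolate, and the second butanoate is then delivered to C7 with reductive loss of the iodoarene; the closest known reaction types are the trivalent-iodine α-acyloxylation of cyclic 1,3-dicarbonyl enols (racemic) and the enantioselective dearomatising oxygenation of naphthols with this C2-symmetric lactamide iodoarene, whose amide arms hydrogen-bond to the iodine-bound carboxylates and shield one face of the planar enolate, so the C7 configuration is reagent-controlled; trione 18 then shifts a C1 proton to O5 under Et3N catalysis to give the conjugated 6H-isochromene-6,8-dione 19 without touching C7.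

Step 8
Reactants: 19 (7R)-3-{3-[(tert-butyldimethylsilyl)oxy]propyl}-5-hydroxy-4-methoxy-7-methyl-6,8-dioxo-7,8-dihydro-6H-isochromen-7-yl butanoate
Product: 20 (7R)-5-hydroxy-3-(3-hydroxypropyl)-4-methoxy-7-methyl-6,8-dioxo-7,8-dihydro-6H-isochromen-7-yl butanoate
Conditions: HF·pyridine, pyridine, THF, 0 °C
Reagents that add atoms: none
Why: Buffered fluoride desilylation of a primary silyl ether should leave the tertiary butanoate, the C4 methyl enol ether and the pyran ring untouched, and C7 has no pathway for epimerisation.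

Compound list
1 | (3-bromopropoxy)(tert-butyl)dimethylsilane | BrCCCO[Si](C)(C)C(C)(C)C | starting material
2 | 2,2-dimethoxyacetaldehyde | COC(OC)C=O | starting material
3 | {3-[(tert-butyldimethylsilyl)oxy]propyl}magnesium bromide | CC(C)(C)[Si](C)(C)OCCC[Mg]Br | intermediate
4 | rac-5-[(tert-butyldimethylsilyl)oxy]-1,1-dimethoxypentan-2-ol | COC(OC)C(O)CCCO[Si](C)(C)C(C)(C)C | intermediate
5 | 3-bromoprop-1-yne (propargyl bromide) | C#CCBr | starting material
6 | rac-tert-butyl{[5,5-dimethoxy-4-(prop-2-yn-1-yloxy)pentyl]oxy}dimethylsilane | COC(OC)C(CCCO[Si](C)(C)C(C)(C)C)OCC#C | intermediate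
7 | 3,4-di-tert-butoxycyclobut-3-ene-1,2-dione (di-tert-butyl squarate) | CC(C)(C)OC1=C(OC(C)(C)C)C(=O)C1=O | starting material
8 | lithium 2,3-di-tert-butoxy-1-methyl-4-oxocyclobut-2-en-1-olate (racemic) | CC(C)(C)OC1=C(OC(C)(C)C)C(C)(O[Li])C1=O | intermediate
9 | 3-tert-butoxy-4-methylcyclobut-3-ene-1,2-dione | CC(C)(C)OC1=C(C)C(=O)C1=O | intermediate
10 | lithium acetylide of 6 | COC(OC)C(CCCO[Si](C)(C)C(C)(C)C)OCC#C[Li] | intermediate
11 | 3-tert-butoxy-4-[3-({5-[(tert-butyldimethylsilyl)oxy]-1,1-dimethoxypentan-2-yl}oxy)prop-1-yn-1-yl]-4-hydroxy-2-methylcyclobut-2-en-1-one (diastereomer mixture, racemic) | CC(C)(C)OC1=C(C)C(=O)C1(O)C#CCOC(CCCO[Si](C)(C)C(C)(C)C)C(OC)OC | intermediate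
12 | (3Z)-3-tert-butoxy-7-({5-[(tert-butyldimethylsilyl)oxy]-1,1-dimethoxypentan-2-yl}oxy)-4-hydroxy-2-methylhepta-1,3-dien-5-yn-1-one (enynylketene, racemic) | O=C=C(C)/C(OC(C)(C)C)=C(/O)C#CCOC(CCCO[Si](C)(C)C(C)(C)C)C(OC)OC | intermediate
13 | rac-2-tert-butoxy-5-[({5-[(tert-butyldimethylsilyl)oxy]-1,1-dimethoxypentan-2-yl}oxy)methyl]-3-methylcyclohexa-2,5-diene-1,4-dione | CC(C)(C)OC1=C(C)C(=O)C(COC(CCCO[Si](C)(C)C(C)(C)C)C(OC)OC)=CC1=O | intermediate
14 | 2-[({5-[(tert-butyldimethylsilyl)oxy]-1-methoxypent-1-en-2-yl}oxy)methyl]-6-methyl-5-[(trimethylsilyl)oxy]cyclohexa-2,5-diene-1,4-dione (E/Z mixture) | COC=C(CCCO[Si](C)(C)C(C)(C)C)OCC1=CC(=O)C(O[Si](C)(C)C)=C(C)C1=O | intermediate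
15 | 3-{3-[(tert-butyldimethylsilyl)oxy]propyl}-4-methoxy-7-methyl-5,6,8-tris[(trimethylsilyl)oxy]-1H-isochromene | COC1=C(CCCO[Si](C)(C)C(C)(C)C)OCc2c1c(O[Si](C)(C)C)c(O[Si](C)(C)C)c(C)c2O[Si](C)(C)C | intermediate
16 | 3-{3-[(tert-butyldimethylsilyl)oxy]propyl}-4-methoxy-7-methyl-1H-isochromene-5,6,8-triol | COC1=C(CCCO[Si](C)(C)C(C)(C)C)OCc2c1c(O)c(O)c(C)c2O | intermediate
17 | 3-{3-[(tert-butyldimethylsilyl)oxy]propyl}-6-hydroxy-4-methoxy-7-methyl-1H-isochromene-5,8-dione | COC1=C(CCCO[Si](C)(C)C(C)(C)C)OCC2=C1C(=O)C(O)=C(C)C2=O | intermediate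
18 | (7R)-3-{3-[(tert-butyldimethylsilyl)oxy]propyl}-4-methoxy-7-methyl-5,6,8-trioxo-5,6,7,8-tetrahydro-1H-isochromen-7-yl butanoate | CCCC(=O)O[C@]1(C)C(=O)C2=C(C(=O)C1=O)C(OC)=C(CCCO[Si](C)(C)C(C)(C)C)OC2 | intermediate
19 | (7R)-3-{3-[(tert-butyldimethylsilyl)oxy]propyl}-5-hydroxy-4-methoxy-7-methyl-6,8-dioxo-7,8-dihydro-6H-isochromen-7-yl butanoate | CCCC(=O)O[C@]1(C)C(=O)C2=COC(CCCO[Si](C)(C)C(C)(C)C)=C(OC)C2=C(O)C1=O | intermediate
20 | (7R)-5-hydroxy-3-(3-hydroxypropyl)-4-methoxy-7-methyl-6,8-dioxo-7,8-dihydro-6H-isochromen-7-yl butanoate | CCCC(=O)O[C@]1(C)C(=O)C2=COC(CCCO)=C(OC)C2=C(O)C1=O | target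

Total step count: 8. Longest linear sequence: 7 steps (1, 2, 4, 5, 6, 7, 8); step 3 is a one-step branch.

Steps most likely to fail

Step 7 (proposed new method). The two flanks of the C6–C7–C8 enolate are nearly alike, so face discrimination may be poor; ligand exchange at iodine may also be slow enough for the ring B enol ether to be oxidised instead. Fallback with known chemistry, from 17: acyloxylation with the achiral reagent PhI(O2CPr)2 (from PhI(OAc)2 and butanoic acid; CH2Cl2, 0 °C) should give racemic trione F1 and, after Et3N-induced tautomerisation, racemic ester F2. Preparative HPLC on an amylose-carbamate chiral stationary phase then separates the enantiomers, and the (7R)-enantiomer is 19.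

Step 6. A kinetically favoured 5-exo closure of C4 onto the substituted carbon C8a, or electron transfer from the electron-rich enol ether to the silylated quinone, may divert the cyclisation. Fallback, from 13: reduction with aqueous Na2S2O4 gives hydroquinone F3. BF3·OEt2 in CH2Cl2 at −40 °C then ionises the acetal and removes the tert-butyl group; the oxocarbenium ion is attacked by C4a, the only free arene position and ortho to a hydroxyl (Friedel–Crafts closure of the oxa-Pomeranz–Fritsch type), to give 4-methoxyisochroman-5,6,8-triol F4 as a cis/trans mixture. Stirring in air gives isochroman hydroxyquinone F5, and catalytic Et3N (or acid) shifts the C4 and C3 hydrogens through the methoxy-stabilised quinone methide to give triol 16, which autoxidises to 17.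

Step 8. Fluoride or pyridine may add to C1 of the pyran ring, or the C7 butanoate may migrate or solvolyse during desilylation. Fallback, from 17: the silyl ether is cleaved first (HF·pyridine, THF, 0 °C), at the stage of the robust hydroxyquinone, to give alcohol F6. The acyloxylation of step 7 is then run on F6, since trivalent-iodine dicarboxylates neither acylate nor oxidise an aliphatic alcohol at −40 °C; this gives trione F7 and, after tautomerisation, 20 directly.

Further compounds
F1 | step 7 | racemic 3-{3-[(tert-butyldimethylsilyl)oxy]propyl}-4-methoxy-7-methyl-5,6,8-trioxo-5,6,7,8-tetrahydro-1H-isochromen-7-yl butanoate | CCCC(=O)OC1(C)C(=O)C2=C(C(=O)C1=O)C(OC)=C(CCCO[Si](C)(C)C(C)(C)C)OC2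
F2 | step 7 | racemic 3-{3-[(tert-butyldimethylsilyl)oxy]propyl}-5-hydroxy-4-methoxy-7-methyl-6,8-dioxo-7,8-dihydro-6H-isochromen-7-yl butanoate | CCCC(=O)OC1(C)C(=O)C2=COC(CCCO[Si](C)(C)C(C)(C)C)=C(OC)C2=C(O)C1=O
F3 | step 6 | rac-2-tert-butoxy-5-[({5-[(tert-butyldimethylsilyl)oxy]-1,1-dimethoxypentan-2-yl}oxy)methyl]-3-methylbenzene-1,4-diol | CC(C)(C)Oc1c(C)c(O)c(COC(CCCO[Si](C)(C)C(C)(C)C)C(OC)OC)cc1O
F4 | step 6 | 3-{3-[(tert-butyldimethylsilyl)oxy]propyl}-4-methoxy-7-methyl-3,4-dihydro-1H-isochromene-5,6,8-triol (cis/trans mixture, racemic) | COC1C(CCCO[Si](C)(C)C(C)(C)C)OCc2c1c(O)c(O)c(C)c2O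
F5 | step 6 | 3-{3-[(tert-butyldimethylsilyl)oxy]propyl}-6-hydroxy-4-methoxy-7-methyl-3,4-dihydro-1H-isochromene-5,8-dione (cis/trans mixture, racemic) | COC1C(CCCO[Si](C)(C)C(C)(C)C)OCC2=C1C(=O)C(O)=C(C)C2=O
F6 | step 8 | 6-hydroxy-3-(3-hydroxypropyl)-4-methoxy-7-methyl-1H-isochromene-5,8-dione | COC1=C(CCCO)OCC2=C1C(=O)C(O)=C(C)C2=O
F7 | step 8 | (7R)-3-(3-hydroxypropyl)-4-methoxy-7-methyl-5,6,8-trioxo-5,6,7,8-tetrahydro-1H-isochromen-7-yl butanoate | CCCC(=O)O[C@]1(C)C(=O)C2=C(C(=O)C1=O)C(OC)=C(CCCO)OC2
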